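**Strategy.** Ring B (C5–C10) is disconnected into the four-carbon unit C7–C6–C5–C10, an (E)-1-silyloxy diene built on ring A, and the two-carbon unit C8–C9, an (E)-2-methyl-2-enal. One enantioselective Diels–Alder reaction joins C7 to C8 and C9 to C10, closes ring B and sets C8, C9 and C10 with a C7 oxygen in place. It exploits the adjacent C7 oxygen and C8 carbinol (the formyl group on C8 is later excised by Baeyer–Villiger oxidation with retention) and the cis relation of the C8 methyl, C9 side chain and C10 methyl; the C5=C6 alkene left behind becomes the handle for H5α and the C6 acetate.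

Key step: step 3

Remark: labdane numbering is used throughout (decalin C1–C10, side chain C11–C16 on C9, C17 methyl on C8, C18/C19 on C4, C20 methyl on C10); α is the face opposite C20.

Assumption: compounds 1, 3 and 4 are purchased; the sense of induction in step 3 is assigned from the formyl C–H···O binding model of this catalyst class, and the (R)-catalyst would be used instead, with nothing else changed, if the first adduct showed the opposite sense.

**Step 1**
Reactants: 1 β-homocyclocitral [(2,6,6-trimethylcyclohex-1-en-1-yl)acetaldehyde]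
Product: 2 (E)-triisopropyl{[2-(2,6,6-trimethylcyclohex-1-en-1-yl)ethenyl]oxy}silane
Conditions: TIPSOTf, Et3N, CH2Cl2, 0 °C to rt
Reagents that add atoms: triisopropylsilyl trifluoromethanesulfonate, CC(C)[Si](C(C)C)(C(C)C)OS(=O)(=O)C(F)(F)F
Why: Soft enolisation and O-silylation of the β,γ-unsaturated aldehyde should give the conjugated dienol silyl ether, the E isomer being favoured because the twisted, fully substituted ring avoids a cis silyloxy group; any Z isomer cannot reach the s-cis geometry and stays behind in step 3.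

**Step 2**
Reactants: 3 3-[(tert-butyldimethylsilyl)oxy]propanal; 4 2-(triphenylphosphoranylidene)propanal
Product: 5 (E)-5-[(tert-butyldimethylsilyl)oxy]-2-methylpent-2-enal
Conditions: toluene, 80 °C
Reagents that add atoms: none
Why: Wittig olefination with the stabilised formyl ylide should give the E trisubstituted enal, with ylide 4 reacting only at the more electrophilic aliphatic aldehyde.

**Step 3**
Reactants: 2 (E)-silyloxy diene; 5 (E)-enal
Product: 6 12-(tert-butyldimethylsilyloxy)-8α-formyl-7α-(triisopropylsilyloxy)-13,14,15,16-tetranorlabd-5-ene (C17 methyl β; H9 α; C20 methyl β)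
Conditions: (S)-3,3-diphenyl-1-(o-tolyl)tetrahydro-1H,3H-pyrrolo[1,2-c][1,3,2]oxazaborole (20 mol %), HNTf2 (18 mol %), CH2Cl2, −78 to −40 °C
Reagents that add atoms: none
Why: The protonated oxazaborolidine binds the formyl oxygen of 5 (B–O coordination plus a formyl C–H···O contact) and lowers its LUMO, and the HOMO of diene 2, polarised towards C10 by the C7 silyloxy donor, adds in a concerted, asynchronous normal-demand [4+2] cycloaddition in which the C9–C10 bond leads and the C7–C8 bond follows, the two components combining one to one with no atom lost. The closest known reaction type is the oxazaborolidinium-catalysed Diels–Alder addition of 2-methyl-3-substituted acroleins to 1-vinylcyclohexene-type and silyloxy dienes, which builds a formyl-bearing quaternary carbon next to the diene terminus in the same way. Ring B is closed as a cyclohexene by intermolecular suprafacial–suprafacial [4+2] cycloaddition across C7 and C10 of the diene, leaving the C5=C6 alkene. C8, C9 and C10 are fixed relative to one another by the endo transition state (formyl under the diene) and the E geometry of 5, which place the C8 methyl and the C9 side chain exo and hence cis to the inside C10 methyl (all β; formyl and H9 α), C7 (silyloxy α) follows from the E geometry of 2, and the absolute sense comes from the catalyst, whose aryl group shields one face of the bound enal so that the diene adds to the Re face of C8. The step needs ortho regioselectivity (oxygenated C7 joined to the formyl-bearing C8), secured by the 1-silyloxy group; endo selectivity, secured because only the hydrogen on C9 then has to sit under the ring beside the C4 gem-dimethyl group; and cycloaddition in preference to Michael-type attack through C6, helped by low temperature and the robust TIPS group.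

**Step 4**
Reactants: 6 Diels–Alder adduct
Product: 8 12-(tert-butyldimethylsilyloxy)-7α-(triisopropylsilyloxy)-13,14,15,16-tetranorlabd-5-en-8α-ol, via C8 formate 7 (not isolated)
Conditions: mCPBA, NaHCO3, CH2Cl2, 0 °C; then K2CO3 (cat.), MeOH, 0 °C
Reagents that add atoms: 3-chloroperoxybenzoic acid, O=C(OO)c1cccc(Cl)c1
Why: Baeyer–Villiger oxidation of the α-quaternary aldehyde should proceed by migration of the tertiary C8 with retention (8α-O, 8β-methyl), the C5=C6 alkene being shielded by the 7α-silyloxy group on one face and the axial C4/C10 methyls on the other; mild methanolysis then cleaves the formate.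

**Step 5**
Reactants: 8 bis-silyl ether
Product: 9 13,14,15,16-tetranorlabd-5-ene-7α,8α,12-triol
Conditions: Bu4NF, THF, 50 °C
Reagents that add atoms: none
Why: Fluoride-mediated desilylation should remove both silyl ethers without touching a stereocentre.

**Step 6**
Reactants: 9 triol
Product: 11 8α,12-epoxy-12-hydroxy-13,14,15,16-tetranorlabd-5-en-7-one (lactol as a mixture of C12 anomers), via open keto aldehyde 10 (not isolated)
Conditions: (COCl)2, DMSO, CH2Cl2, −78 °C; Et3N, −78 to 0 °C
Reagents that add atoms: none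
Why: Swern oxidation should convert the allylic C7 alcohol into the enone and the primary alcohol into the aldehyde, which the non-oxidisable 8α-hydroxyl captures as the trans-fused five-membered lactol; the activated sulfoxide is spent before the lactol forms, which guards against over-oxidation to the lactone.

**Step 7**
Reactants: 11 enone lactol
Product: 12 8α,12-epoxy-12-hydroxy-13,14,15,16-tetranorlabdan-7-one (5α-H; mixture of C12 anomers)
Conditions: H2 (3 atm), Pd/C, EtOAc, rt
Reagents that add atoms: none
Why: Catalytic hydrogenation of the enone should deliver hydrogen to the α face, opposite the axial 4β and C10 methyl groups, giving the trans-decalin (H5α).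

**Step 8**
Reactants: 12 keto lactol
Product: 14 (12Z)-8α-hydroxy-13-iodo-14,15-dinorlabd-12-en-7-one, via open hydroxy aldehyde 13 (not isolated)
Conditions: EtPPh3I, n-BuLi, THF, rt; I2, −78 °C; NaN(SiMe3)2, −78 °C; then 12, −78 to −20 °C (ylide 3 equiv)
Reagents that add atoms: ethyltriphenylphosphonium iodide, CC[P+](c1ccccc1)(c1ccccc1)c1ccccc1.[I-]; iodine, II
Why: In this Stork–Zhao-type Wittig olefination the lactol opens to aldehyde 13 under the basic ylide, and the α-iodo ylide should give the (Z)-2-iodoalkene (iodine cis to C11) through the kinetic cis-oxaphosphetane, the hindered C7 ketone staying untouched.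

**Step 9**
Reactants: 14 (Z)-vinyl iodide
Product: 15 (12Z)-8α-hydroxylabda-12,14-dien-7-one
Conditions: tributyl(vinyl)stannane, Pd(PPh3)4 (5 mol %), copper iodide CuI (10 mol %), DMF, rt to 40 °C
Reagents that add atoms: tributyl(vinyl)stannane, C=C[Sn](CCCC)(CCCC)CCCC
Why: Stille coupling proceeds with retention of alkene geometry, so the vinyl group should end cis to C11 (12Z); ketone and free tertiary alcohol are tolerated.

**Step 10**
Reactants: 15 dienyl ketone
Product: 17 (12Z)-6α,8α-dihydroxylabda-12,14-dien-7-one, via dipotassium enolate 16 (not isolated)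
Conditions: KN(SiMe3)2 (2.5 equiv), THF, −78 °C; 2-(phenylsulfonyl)-3-phenyloxaziridine, −78 °C; AcOH quench
Reagents that add atoms: 2-(phenylsulfonyl)-3-phenyloxaziridine, O=S(=O)(c1ccccc1)N1OC1c1ccccc1
Why: Enolate hydroxylation with an N-sulfonyloxaziridine: the ketone can enolise only towards C6 (C8 is quaternary), and the oxidant should approach C6 from the α face, away from the axial 4β and C10 methyls, giving the equatorial 6α-alcohol without touching the diene.

**Step 11**
Reactants: 17 6α-hydroxy ketone
Product: 18 (12Z)-6α-acetoxy-8α-hydroxylabda-12,14-dien-7-one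
Conditions: Ac2O, DMAP (cat.), pyridine, CH2Cl2, 0 °C to rt
Reagents that add atoms: acetic anhydride, CC(=O)OC(C)=O
Why: DMAP-catalysed acylation should esterify the secondary 6α-hydroxyl only, the tertiary 8α-hydroxyl being too hindered under these conditions.

**Step 12**
Reactants: 18 6α-acetoxy ketone
Product: 19 (12Z)-6α-acetoxylabda-12,14-diene-7β,8α-diol (target)
Conditions: NaBH4, CeCl3·7H2O, MeOH, −40 °C
Reagents that add atoms: none
Why: Borohydride reduction under cerium-buffered, cold conditions (which also suppress 6→7 acetyl migration) should deliver hydride axially from the α face, anti to the axial 8β-methyl, giving the equatorial 7β-alcohol.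

**Compound list**

1 | β-homocyclocitral, 2-(2,6,6-trimethylcyclohex-1-en-1-yl)acetaldehyde | CC1=C(CC=O)C(C)(C)CCC1 | starting material
2 | (E)-triisopropyl{[2-(2,6,6-trimethylcyclohex-1-en-1-yl)ethenyl]oxy}silane | CC1=C(/C=C/O[Si](C(C)C)(C(C)C)C(C)C)C(C)(C)CCC1 | intermediate
3 | 3-[(tert-butyldimethylsilyl)oxy]propanal | CC(C)(C)[Si](C)(C)OCCC=O | starting material
4 | 2-(triphenylphosphoranylidene)propanal | CC(C=O)=P(c1ccccc1)(c1ccccc1)c1ccccc1 | starting material
5 | (E)-5-[(tert-butyldimethylsilyl)oxy]-2-methylpent-2-enal | CC(C)(C)[Si](C)(C)OCC/C=C(\C)C=O | intermediate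
6 | 12-(tert-butyldimethylsilyloxy)-8α-formyl-7α-(triisopropylsilyloxy)-13,14,15,16-tetranorlabd-5-ene | CC(C)(C)[Si](C)(C)OCC[C@H]1[C@](C)(C=O)[C@H](O[Si](C(C)C)(C(C)C)C(C)C)C=C2C(C)(C)CCC[C@@]21C | intermediate
7 | 12-(tert-butyldimethylsilyloxy)-7α-(triisopropylsilyloxy)-13,14,15,16-tetranorlabd-5-en-8α-yl formate | CC(C)(C)[Si](C)(C)OCC[C@H]1[C@](C)(OC=O)[C@H](O[Si](C(C)C)(C(C)C)C(C)C)C=C2C(C)(C)CCC[C@@]21C | intermediate (not isolated)
8 | 12-(tert-butyldimethylsilyloxy)-7α-(triisopropylsilyloxy)-13,14,15,16-tetranorlabd-5-en-8α-ol | CC(C)(C)[Si](C)(C)OCC[C@H]1[C@](C)(O)[C@H](O[Si](C(C)C)(C(C)C)C(C)C)C=C2C(C)(C)CCC[C@@]21C | intermediate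
9 | 13,14,15,16-tetranorlabd-5-ene-7α,8α,12-triol | OCC[C@H]1[C@](C)(O)[C@H](O)C=C2C(C)(C)CCC[C@@]21C | intermediate
10 | 8α-hydroxy-7-oxo-13,14,15,16-tetranorlabd-5-en-12-al (open form) | O=CC[C@H]1[C@](C)(O)C(=O)C=C2C(C)(C)CCC[C@@]21C | intermediate (not isolated)
11 | 8α,12-epoxy-12-hydroxy-13,14,15,16-tetranorlabd-5-en-7-one (lactol, C12 anomers) | OC3C[C@H]1[C@](C)(O3)C(=O)C=C2C(C)(C)CCC[C@@]21C | intermediate
12 | 8α,12-epoxy-12-hydroxy-13,14,15,16-tetranorlabdan-7-one (5α-H; lactol, C12 anomers) | OC3C[C@H]1[C@](C)(O3)C(=O)C[C@H]2C(C)(C)CCC[C@@]21C | intermediate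
13 | 8α-hydroxy-7-oxo-13,14,15,16-tetranorlabdan-12-al (open form) | O=CC[C@H]1[C@](C)(O)C(=O)C[C@H]2C(C)(C)CCC[C@@]21C | intermediate (not isolated)
14 | (12Z)-8α-hydroxy-13-iodo-14,15-dinorlabd-12-en-7-one | C/C(I)=C/C[C@H]1[C@](C)(O)C(=O)C[C@H]2C(C)(C)CCC[C@@]21C | intermediate
15 | (12Z)-8α-hydroxylabda-12,14-dien-7-one | C=C/C(C)=C\C[C@H]1[C@](C)(O)C(=O)C[C@H]2C(C)(C)CCC[C@@]21C | intermediate
16 | dipotassium 8-alkoxide C6=C7 enolate of 15 | C=C/C(C)=C\C[C@H]1[C@](C)([O-])C([O-])=C[C@H]2C(C)(C)CCC[C@@]21C.[K+].[K+] | intermediate (not isolated)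
17 | (12Z)-6α,8α-dihydroxylabda-12,14-dien-7-one | C=C/C(C)=C\C[C@H]1[C@](C)(O)C(=O)[C@H](O)[C@H]2C(C)(C)CCC[C@@]21C | intermediate
18 | (12Z)-6α-acetoxy-8α-hydroxylabda-12,14-dien-7-one | C=C/C(C)=C\C[C@H]1[C@](C)(O)C(=O)[C@H](OC(C)=O)[C@H]2C(C)(C)CCC[C@@]21C | intermediate
19 | (12Z)-6α-acetoxylabda-12,14-diene-7β,8α-diol; (1R,2S,3S,4R,4aS,8aS)-2,3-dihydroxy-2,5,5,8a-tetramethyl-1-[(2Z)-3-methylpenta-2,4-dien-1-yl]decahydronaphthalen-4-yl acetate | C=C/C(C)=C\C[C@H]1[C@](C)(O)[C@@H](O)[C@H](OC(C)=O)[C@H]2C(C)(C)CCC[C@@]21C | target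

**Step count.** Total: 12 steps. Longest linear sequence: 11 steps (step 1 or step 2, then steps 3–12).

**Steps most likely to fail**

Step 3 (key cycloaddition). Bond formation at the fully substituted C10 terminus may be too slow with the singly activated enal 5, so that acid-induced loss of the dienol silyl ether or Michael-type addition through C6 overtakes the cycloaddition, or facial control is eroded. The fallback sets out from 2 and uses the purchased, doubly activated dienophile ethyl (E)-3-methyl-4-oxobut-2-enoate (CCOC(=O)/C=C(\C)C=O) under the same catalyst. The formyl group again directs C7 to C8 and sits endo, which should give the 8α-formyl 9β-ester adduct F1. mCPBA/NaHCO3 converts the aldehyde into the C8 formate F2, and LiAlH4 reduces formate and ester together to the 8α,11-diol F3. SO3·pyridine/DMSO/Et3N gives the 8α-hydroxy 11-aldehyde F4, and non-basic methylenation (Zn, CH2Br2, TiCl4), chosen to avoid retro-aldol opening, gives the C9 vinyl compound F5. 9-BBN followed by H2O2/NaOH hydroborates only the terminal vinyl group to give the 8α,12-diol F6, and Bu4NF removes the TIPS group, returning to the route at 9.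

Step 4 (Baeyer–Villiger oxidation). Peracid epoxidation of the C5=C6 alkene, or hydride instead of alkyl migration (giving the acid), may compete with formate formation. The fallback sets out from 6 and reaches the same alcohol by a carboxy-inversion sequence with no free peracid present during the migration. NaClO2/NaH2PO4/2-methyl-2-butene gives the C8 carboxylic acid F7. DCC with mCPBA at 0 °C gives the acyl 3-chlorobenzoyl peroxide F8. Warming in CH3CN (50 °C) effects the carboxy-inversion rearrangement, with retention at C8, to the mixed carbonic anhydride F9. K2CO3/MeOH then cleaves it and returns to the route at 8.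

Step 8 (iodo-olefination of the lactol). Ring opening of the lactol may be slow under the basic ylide, and the thermally fragile α-iodo ylide may decompose or give eroded Z selectivity. The fallback sets out from 12 and builds the Z geometry by two stereospecific couplings. CBr4/PPh3 (Ramirez olefination, CH2Cl2, 0 °C) gives the 1,1-dibromoalkene F10. Trans-selective Negishi monomethylation (MeZnCl, PdCl2(DPEphos) cat., THF) replaces the bromine trans to C11 and gives the (Z)-bromoalkene F11. Stille coupling with tributyl(vinyl)stannane (Pd(P(t-Bu)3)2 cat., retention) returns to the route at 15.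

**Further compounds**

F1 | step 3 | ethyl 8α-formyl-7α-(triisopropylsilyloxy)-12,13,14,15,16-pentanorlabd-5-en-11-oate | CCOC(=O)[C@H]1[C@](C)(C=O)[C@H](O[Si](C(C)C)(C(C)C)C(C)C)C=C2C(C)(C)CCC[C@@]21C
F2 | step 3 | ethyl 8α-(formyloxy)-7α-(triisopropylsilyloxy)-12,13,14,15,16-pentanorlabd-5-en-11-oate | CCOC(=O)[C@H]1[C@](C)(OC=O)[C@H](O[Si](C(C)C)(C(C)C)C(C)C)C=C2C(C)(C)CCC[C@@]21C
F3 | step 3 | 7α-(triisopropylsilyloxy)-12,13,14,15,16-pentanorlabd-5-ene-8α,11-diol | OC[C@H]1[C@](C)(O)[C@H](O[Si](C(C)C)(C(C)C)C(C)C)C=C2C(C)(C)CCC[C@@]21C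
F4 | step 3 | 8α-hydroxy-7α-(triisopropylsilyloxy)-12,13,14,15,16-pentanorlabd-5-en-11-al | O=C[C@H]1[C@](C)(O)[C@H](O[Si](C(C)C)(C(C)C)C(C)C)C=C2C(C)(C)CCC[C@@]21C
F5 | step 3 | 7α-(triisopropylsilyloxy)-13,14,15,16-tetranorlabda-5,11-dien-8α-ol | C=C[C@H]1[C@](C)(O)[C@H](O[Si](C(C)C)(C(C)C)C(C)C)C=C2C(C)(C)CCC[C@@]21C
F6 | step 3 | 7α-(triisopropylsilyloxy)-13,14,15,16-tetranorlabd-5-ene-8α,12-diol | OCC[C@H]1[C@](C)(O)[C@H](O[Si](C(C)C)(C(C)C)C(C)C)C=C2C(C)(C)CCC[C@@]21C
F7 | step 4 | 12-(tert-butyldimethylsilyloxy)-7α-(triisopropylsilyloxy)-13,14,15,16-tetranorlabd-5-ene-8α-carboxylic acid | CC(C)(C)[Si](C)(C)OCC[C@H]1[C@](C)(C(=O)O)[C@H](O[Si](C(C)C)(C(C)C)C(C)C)C=C2C(C)(C)CCC[C@@]21C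
F8 | step 4 | mixed peroxide of acid F7 with 3-chlorobenzoic acid (acyl 3-chlorobenzoyl peroxide) | CC(C)(C)[Si](C)(C)OCC[C@H]1[C@](C)(C(=O)OOC(=O)c3cccc(Cl)c3)[C@H](O[Si](C(C)C)(C(C)C)C(C)C)C=C2C(C)(C)CCC[C@@]21C
F9 | step 4 | 8α-yl 3-chlorobenzoyl carbonate (mixed carbonic anhydride of alcohol 8) | CC(C)(C)[Si](C)(C)OCC[C@H]1[C@](C)(OC(=O)OC(=O)c3cccc(Cl)c3)[C@H](O[Si](C(C)C)(C(C)C)C(C)C)C=C2C(C)(C)CCC[C@@]21C
F10 | step 8 | 13,13-dibromo-8α-hydroxy-14,15,16-trinorlabd-12-en-7-one | BrC(Br)=CC[C@H]1[C@](C)(O)C(=O)C[C@H]2C(C)(C)CCC[C@@]21C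
F11 | step 8 | (12Z)-13-bromo-8α-hydroxy-14,15-dinorlabd-12-en-7-one | C/C(Br)=C/C[C@H]1[C@](C)(O)C(=O)C[C@H]2C(C)(C)CCC[C@@]21C
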